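Late in the earlier runs the readings stood flat: at 60.0 min alpha read 13.8% target and 12.4% uncatalysed product, and theta and zeta were flat as well.

| setting | theta | alpha | zeta | flask |
|---|---|---|---|---|
| starting material | 0.10 M | 0.10 M | 0.20 M | 0.10 M |
| coupling partner | 0.15 M | 0.15 M | 0.15 M | 0.150 M |
| free catalyst | 0.50 mM | 0.75 mM | 1 mM | 1.0 mM |
| second catalyst | 2 mM | 2 mM | 2 mM | 2.0 mM |
| remark | run made earlier | run made earlier | run made earlier |  |
| time |  |  |  | 80 min |

| run | time / min | target / % | uncatalysed product / % |
|---|---|---|---|
| theta | 10.0 | 6.1 | 14.6 |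
| theta | 20.0 | 9.2 | 14.9 |
| theta | 30.0 | 11.2 | 13.9 |
| theta | 40.0 | 11.1 | 14.9 |
| theta | 50.0 | 10.5 | 13.4 |
| theta | 60.0 | 10.8 | 15.1 |
| alpha | 5.00 | 4.4 | 11.9 |
| alpha | 8.00 | 8.4 | 12.0 |
| alpha | 15.0 | 12.0 | 13.0 |
| alpha | 25.0 | 12.8 | 13.0 |
| alpha | 40.0 | 13.0 | 12.4 |
| alpha | 60.0 | 13.8 | 12.4 |
| zeta | 6.00 | 7.1 | 10.2 |
| zeta | 15.0 | 9.8 | 11.0 |
| zeta | 30.0 | 10.0 | 10.5 |
| zeta | 50.0 | 9.7 | 10.5 |
| zeta | 60.0 | 9.5 | 11.9 |

(standard deviation of a reading: 0.5 percentage points)

* ratio of target to uncatalysed product at 8.0 s
* ratio of target to uncatalysed product at 80 min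
* which of target and uncatalysed product there is more of at 80 min

First I asked how the rates of the two products compare. Each step takes one coupling partner, so the partner cancels from the ratio of their rates, which follows second catalyst times intermediate over starting material.

Next I asked how that ratio drifts. Early on, intermediate builds up in proportion to free catalyst and time, so this selectivity should climb in a straight line, with a slope proportional to both catalysts.

Alpha's first reading, at 5.00 min, gave a ratio of 0.370. Dividing by that time and scaling from 0.75 mM to 1.0 mM of free catalyst, at the same second catalyst, gave 0.0986 min⁻¹ for this flask. This is the ratio gain, the mean climb of the product ratio per minute up to that reading, scaled to this flask; that reading may already lie past the straight stretch, so the gain is a chord and not the slope at the start. At 8.0 s it gave me 0.0131.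

Last I asked who leads at the end. Alpha's late ratio, scaled the same way, gave me 1.48, so I expected target to lead.

The forecast gave 0.006 at 8.0 s and 1.4 at 80 min, with target ahead, reasoning that “The target must wait for intermediate”. Its early ratio is lower than mine.

The flask gave 0.0256 and 1.29, with 15.4% target against 11.9% uncatalysed product, so target led. The early ratio was twice my figure.

    starting material + free catalyst → free catalyst + intermediate (k = 2.60 M⁻¹ s⁻¹)
    coupling partner + second catalyst + intermediate → second catalyst + target (k = 14.0 M⁻² s⁻¹)
    starting material + coupling partner → uncatalysed product (k = 0.0110 M⁻¹ s⁻¹)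
    2 coupling partner → self-condensation product (k = 0.0690 M⁻¹ s⁻¹)
    target → over-reaction product (k = 5.60 × 10⁻⁶ s⁻¹)

At 4.17 min this flask used coupling partner 2.5 times faster in self-condensation than in making target. At 80 min its coupling partner stood at 0%, with 72.3% still as intermediate. In the neighbour flask with 0.0080 M of second catalyst, the ratio gain rises by a factor of 4.00 to 0.394 min⁻¹, which puts its early ratio at 0.103; the simulation gave 0.0995.

The earlier runs and the new flask stem from a simulated flask with constants of no real substance; noise was put on by code.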